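**Plan** (terpenoid numbering of the decalin: C3 carbinol, C4 gem-dimethyl, C5/C10 ring fusion, C8 methylene carbon, C9 side-chain carbon, chain from C11)
Cuts: C11–C12 (alkyl Grignard + farnesyl chloride); C9–C10 (proton-initiated closure of ring B from a monocyclic keto ester, C8 methylene from the ketone); C5–C6 (Negishi coupling at a C5 enol triflate); last, ring A at C1–C2 and C3–C4 together.
Enabling feature: in ring A the quaternary C4 lies between C3 and C5, and C1 is β to C5 through C10. With C3 and C5 at the ketone level ring A is 2,2,4-trimethylcyclohexane-1,3-dione, made in one operation from malonate (C2, C3) and isopropenyl isopropyl ketone (C1, C10, C5, C4) by Michael addition and Claisen closure.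
Forward order: ring A (steps 1–3), chain at C5 (4–6), ring B (7), C8/C11 adjustment (8–10), side chain (11), desilylation (12).
Stereochemistry: C3 from a CBS reduction; C5, C10 and C9 relayed from C3 in the cyclisation (trans-fusion, chair); 13E,17E carried in from (2E,6E)-farnesyl chloride.

Key step: step 1

Remark: 2,4-dimethylpent-1-en-3-one, (3-ethoxy-3-oxopropyl)zinc bromide in THF and (2E,6E)-farnesyl chloride are treated as catalogue reagents.

Step 1
Reactants: 1 diethyl malonate; 2 2,4-dimethylpent-1-en-3-one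
Product: 5 2,2,4-trimethylcyclohexane-1,3-dione, via Michael adduct 3 (not isolated), via cyclic keto ester 4 (not isolated)
Conditions: NaOEt (2.2 equiv), EtOH, 0 °C → reflux; then 6 M HCl, reflux
Reagents that add atoms: none
Why: Ethoxide forms the malonate anion, which adds to the CH2 terminus of enone 2 (Michael addition, C1–C2); under the equilibrating conditions the tertiary enolate of the isopropyl ketone (C4) then attacks one malonate ester carbonyl (Claisen acylation, C3–C4), and hot aqueous acid hydrolyses and decarboxylates the remaining ester. The closest known reaction type is the Michael–Claisen annulation of malonate with an enone used to make dimedone. Ring A closes by a 6-exo-trig acyl substitution. No stereocentre of the target is set: the methyl-bearing carbon (later C10) forms without control and is flattened in step 4. The step needs 1,4-addition and closure through C4; every other enolate/carbonyl pairing could only give a four-membered ring, and the doubly activated C2–H of 4 is the thermodynamic sink that makes acylation at the non-enolisable quaternary centre irreversible.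

Step 2
Reactants: 5 2,2,4-trimethylcyclohexane-1,3-dione
Product: 6 (3S)-3-hydroxy-2,2,6-trimethylcyclohexan-1-one
Conditions: (R)-2-methyl-CBS-oxazaborolidine (10 mol %), BH3·SMe2, THF, −30 °C; then MeOH, aq. NH4Cl
Reagents that add atoms: none
Why: CBS reduction: the carbonyl flanked by CH2 is the less hindered one and should react first, and the (R)-oxazaborolidine, which treats the quaternary carbon as the large substituent, should deliver hydride to give the (S)-carbinol (the future C3) whatever the configuration of the remote methyl-bearing carbon.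

Step 3
Reactants: 6 (3S)-3-hydroxy-2,2,6-trimethylcyclohexan-1-one
Product: 7 (3S)-3-[(tert-butyldiphenylsilyl)oxy]-2,2,6-trimethylcyclohexan-1-one
Conditions: TBDPSCl, imidazole, DMAP (cat.), DMF, 50 °C
Reagents that add atoms: tert-butyl(chloro)diphenylsilane, CC(C)(C)[Si](Cl)(c1ccccc1)c1ccccc1
Why: Silyl ether formation gives a base- and Lewis-acid-stable, bulky group that blocks retro-aldol cleavage in the enolate chemistry and later shields one face of ring A.

Step 4
Reactants: 7 (3S)-3-[(tert-butyldiphenylsilyl)oxy]-2,2,6-trimethylcyclohexan-1-one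
Product: 8 (5S)-5-[(tert-butyldiphenylsilyl)oxy]-2,6,6-trimethylcyclohex-1-en-1-yl trifluoromethanesulfonate
Conditions: KN(SiMe3)2, THF, −78 °C; PhNTf2, −78 °C → 0 °C; aq. NH4Cl
Reagents that add atoms: N-phenylbis(trifluoromethanesulfonimide), O=S(=O)(N(c1ccccc1)S(=O)(=O)C(F)(F)F)C(F)(F)F
Why: The ketone can enolise only towards the methyl-bearing carbon (the other α-carbon is quaternary), so O-sulfonylation of the potassium enolate should give a single enol triflate and removes the uncontrolled stereocentre.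

Step 5
Reactants: 8 (5S)-5-[(tert-butyldiphenylsilyl)oxy]-2,6,6-trimethylcyclohex-1-en-1-yl trifluoromethanesulfonate
Product: 9 ethyl 3-[(5S)-5-[(tert-butyldiphenylsilyl)oxy]-2,6,6-trimethylcyclohex-1-en-1-yl]propanoate
Conditions: BrZnCH2CH2CO2Et, Pd(PPh3)4 (5 mol %), LiCl, THF, 60 °C
Reagents that add atoms: (3-ethoxy-3-oxopropyl)zinc bromide, CCOC(=O)CC[Zn]Br
Why: Negishi cross-coupling of the enol triflate with the zinc homoenolate forms C5–C6 at sp2 carbon and fixes the tetrasubstituted C5=C10 alkene.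

Step 6
Reactants: 9 ethyl 3-[(5S)-5-[(tert-butyldiphenylsilyl)oxy]-2,6,6-trimethylcyclohex-1-en-1-yl]propanoate
Product: 10 ethyl 5-[(5S)-5-[(tert-butyldiphenylsilyl)oxy]-2,6,6-trimethylcyclohex-1-en-1-yl]-3-oxopentanoate
Conditions: EtOAc, LiN(iPr)2 (3 equiv each), THF, −78 °C; then 9, −78 °C → 0 °C; aq. NH4Cl
Reagents that add atoms: ethyl acetate, CCOC(C)=O
Why: Crossed Claisen condensation of the ester with excess lithium enolate of ethyl acetate, driven by deprotonation of the keto ester formed.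

Step 7
Reactants: 10 ethyl 5-[(5S)-5-[(tert-butyldiphenylsilyl)oxy]-2,6,6-trimethylcyclohex-1-en-1-yl]-3-oxopentanoate
Product: 11 ethyl (1R,4aR,6S,8aS)-6-[(tert-butyldiphenylsilyl)oxy]-5,5,8a-trimethyl-2-oxodecahydronaphthalene-1-carboxylate
Conditions: SnCl4 (2 equiv), CH2Cl2, −40 °C → 0 °C
Reagents that add atoms: none
Why: Cation–olefin cyclisation with a keto ester terminator: axial protonation at C5 should occur on the face opposite the bulky C3 silyloxy group and anti to the axial C4 methyl, and the C10 cation is then captured by the enol carbon C9 through a chair transition state, which should give the trans-decalin with axial C10 methyl while the epimerisable C9 ester settles equatorial.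

Step 8
Reactants: 11 ethyl (1R,4aR,6S,8aS)-6-[(tert-butyldiphenylsilyl)oxy]-5,5,8a-trimethyl-2-oxodecahydronaphthalene-1-carboxylate
Product: 12 ethyl (1S,4aR,6S,8aS)-6-[(tert-butyldiphenylsilyl)oxy]-5,5,8a-trimethyl-2-methylidenedecahydronaphthalene-1-carboxylate
Conditions: Ph3PCH3Br, KOtBu, toluene, rt → 80 °C
Reagents that add atoms: methyltriphenylphosphonium bromide, C[P+](c1ccccc1)(c1ccccc1)c1ccccc1.[Br-]
Why: Wittig methylenation of the hindered C8 ketone installs the exocyclic methylene; C9 should keep its equatorial ester.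

Step 9
Reactants: 12 ethyl (1S,4aR,6S,8aS)-6-[(tert-butyldiphenylsilyl)oxy]-5,5,8a-trimethyl-2-methylidenedecahydronaphthalene-1-carboxylate
Product: 13 [(1S,4aR,6S,8aS)-6-[(tert-butyldiphenylsilyl)oxy]-5,5,8a-trimethyl-2-methylidenedecahydronaphthalen-1-yl]methanol
Conditions: LiAlH4, Et2O, 0 °C
Reagents that add atoms: none
Why: Hydride reduction of the ester to the primary alcohol (C11); the isolated alkene and the silyl ether are inert.

Step 10
Reactants: 13 [(1S,4aR,6S,8aS)-6-[(tert-butyldiphenylsilyl)oxy]-5,5,8a-trimethyl-2-methylidenedecahydronaphthalen-1-yl]methanol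
Product: 14 (1S,4aR,6S,8aS)-1-(bromomethyl)-6-[(tert-butyldiphenylsilyl)oxy]-5,5,8a-trimethyl-2-methylidenedecahydronaphthalene
Conditions: CBr4, PPh3, CH2Cl2, 0 °C
Reagents that add atoms: carbon tetrabromide, BrC(Br)(Br)Br
Why: Appel bromination of the primary, β-branched alcohol under neutral conditions.

Step 11
Reactants: 14 (1S,4aR,6S,8aS)-1-(bromomethyl)-6-[(tert-butyldiphenylsilyl)oxy]-5,5,8a-trimethyl-2-methylidenedecahydronaphthalene; 15 (2E,6E)-1-chloro-3,7,11-trimethyldodeca-2,6,10-triene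
Product: 17 (1S,4aR,6S,8aR)-6-[(tert-butyldiphenylsilyl)oxy]-5,5,8a-trimethyl-2-methylidene-1-[(3E,7E)-4,8,12-trimethyltrideca-3,7,11-trien-1-yl]decahydronaphthalene, via Grignard reagent 16 (not isolated)
Conditions: Mg, THF, 45 °C; then 15, Li2CuCl4 (3 mol %), THF, −20 °C → rt
Reagents that add atoms: none
Why: Copper-catalysed coupling of the primary alkyl Grignard reagent with the allylic chloride at its CH2 terminus (SN2 rather than SN2′) forms C11–C12 and should keep the 2E,6E geometry, which becomes 13E,17E.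

Step 12
Reactants: 17 (1S,4aR,6S,8aR)-6-[(tert-butyldiphenylsilyl)oxy]-5,5,8a-trimethyl-2-methylidene-1-[(3E,7E)-4,8,12-trimethyltrideca-3,7,11-trien-1-yl]decahydronaphthalene
Product: 18 (2S,4aR,5S,8aR)-1,1,4a-trimethyl-6-methylidene-5-[(3E,7E)-4,8,12-trimethyltrideca-3,7,11-trien-1-yl]decahydronaphthalen-2-ol (CNP0192094.1)
Conditions: Bu4NF, THF, 50 °C
Reagents that add atoms: none
Why: Fluoride-mediated desilylation frees the C3 hydroxyl without touching the four alkenes.

**Compound list**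
1 | diethyl malonate | CCOC(=O)CC(=O)OCC | starting material
2 | 2,4-dimethylpent-1-en-3-one | CC(C)C(=O)C(C)=C | starting material
3 | diethyl 2-(2,4-dimethyl-3-oxopentyl)propanedioate (racemic) | CCOC(=O)C(CC(C)C(=O)C(C)C)C(=O)OCC | intermediate
4 | ethyl 3,3,5-trimethyl-2,4-dioxocyclohexane-1-carboxylate (stereoisomer mixture) | CCOC(=O)C1CC(C)C(=O)C(C)(C)C1=O | intermediate
5 | 2,2,4-trimethylcyclohexane-1,3-dione (racemic) | CC1CCC(=O)C(C)(C)C1=O | intermediate
6 | (3S)-3-hydroxy-2,2,6-trimethylcyclohexan-1-one (both C6 epimers) | CC1CC[C@H](O)C(C)(C)C1=O | intermediate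
7 | (3S)-3-[(tert-butyldiphenylsilyl)oxy]-2,2,6-trimethylcyclohexan-1-one (both C6 epimers) | CC1CC[C@H](O[Si](c2ccccc2)(c2ccccc2)C(C)(C)C)C(C)(C)C1=O | intermediate
8 | (5S)-5-[(tert-butyldiphenylsilyl)oxy]-2,6,6-trimethylcyclohex-1-en-1-yl trifluoromethanesulfonate | CC1=C(OS(=O)(=O)C(F)(F)F)C(C)(C)[C@@H](O[Si](c2ccccc2)(c2ccccc2)C(C)(C)C)CC1 | intermediate
9 | ethyl 3-[(5S)-5-[(tert-butyldiphenylsilyl)oxy]-2,6,6-trimethylcyclohex-1-en-1-yl]propanoate | CCOC(=O)CCC1=C(C)CC[C@H](O[Si](c2ccccc2)(c2ccccc2)C(C)(C)C)C1(C)C | intermediate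
10 | ethyl 5-[(5S)-5-[(tert-butyldiphenylsilyl)oxy]-2,6,6-trimethylcyclohex-1-en-1-yl]-3-oxopentanoate | CCOC(=O)CC(=O)CCC1=C(C)CC[C@H](O[Si](c2ccccc2)(c2ccccc2)C(C)(C)C)C1(C)C | intermediate
11 | ethyl (1R,4aR,6S,8aS)-6-[(tert-butyldiphenylsilyl)oxy]-5,5,8a-trimethyl-2-oxodecahydronaphthalene-1-carboxylate (trans-fused) | O=C1CC[C@H]2C(C)(C)[C@@H](O[Si](c3ccccc3)(c3ccccc3)C(C)(C)C)CC[C@]2(C)[C@H]1C(=O)OCC | intermediate
12 | ethyl (1S,4aR,6S,8aS)-6-[(tert-butyldiphenylsilyl)oxy]-5,5,8a-trimethyl-2-methylidenedecahydronaphthalene-1-carboxylate | C=C1CC[C@H]2C(C)(C)[C@@H](O[Si](c3ccccc3)(c3ccccc3)C(C)(C)C)CC[C@]2(C)[C@H]1C(=O)OCC | intermediate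
13 | [(1S,4aR,6S,8aS)-6-[(tert-butyldiphenylsilyl)oxy]-5,5,8a-trimethyl-2-methylidenedecahydronaphthalen-1-yl]methanol | C=C1CC[C@H]2C(C)(C)[C@@H](O[Si](c3ccccc3)(c3ccccc3)C(C)(C)C)CC[C@]2(C)[C@H]1CO | intermediate
14 | (1S,4aR,6S,8aS)-1-(bromomethyl)-6-[(tert-butyldiphenylsilyl)oxy]-5,5,8a-trimethyl-2-methylidenedecahydronaphthalene | C=C1CC[C@H]2C(C)(C)[C@@H](O[Si](c3ccccc3)(c3ccccc3)C(C)(C)C)CC[C@]2(C)[C@H]1CBr | intermediate
15 | (2E,6E)-1-chloro-3,7,11-trimethyldodeca-2,6,10-triene ((2E,6E)-farnesyl chloride) | ClC/C=C(\C)CC/C=C(\C)CCC=C(C)C | starting material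
16 | Grignard reagent of 14 (C11–MgBr, ring configuration as in 14) | C=C1CC[C@H]2C(C)(C)[C@@H](O[Si](c3ccccc3)(c3ccccc3)C(C)(C)C)CC[C@]2(C)[C@H]1C[Mg]Br | intermediate
17 | (1S,4aR,6S,8aR)-6-[(tert-butyldiphenylsilyl)oxy]-5,5,8a-trimethyl-2-methylidene-1-[(3E,7E)-4,8,12-trimethyltrideca-3,7,11-trien-1-yl]decahydronaphthalene | C=C1CC[C@H]2C(C)(C)[C@@H](O[Si](c3ccccc3)(c3ccccc3)C(C)(C)C)CC[C@]2(C)[C@H]1CC/C=C(\C)CC/C=C(\C)CCC=C(C)C | intermediate
18 | (2S,4aR,5S,8aR)-1,1,4a-trimethyl-6-methylidene-5-[(3E,7E)-4,8,12-trimethyltrideca-3,7,11-trien-1-yl]decahydronaphthalen-2-ol (CNP0192094.1) | C=C1CC[C@H]2C(C)(C)[C@@H](O)CC[C@]2(C)[C@H]1CC/C=C(\C)CC/C=C(\C)CCC=C(C)C | target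

**Count**
Total steps: 12. Longest linear sequence: 12 steps (1 and 2 to 18).

**Steps most likely to fail**

Step 7. What may go wrong: protonation of the ring alkene with too little face control from C3, acid-induced loss of the silyl ether, and O- instead of C-alkylation of the enol. Fallback (radical closure, C5 hydrogen set afterwards): from 10, Mn(OAc)3·2H2O and Cu(OAc)2 in AcOH should effect an oxidative radical cyclisation in which the keto ester radical adds to C10 and the C5 radical is oxidised to the alkene. This gives ethyl 6-[(tert-butyldiphenylsilyl)oxy]-5,5,8a-trimethyl-2-oxo-1,2,3,5,6,7,8,8a-octahydronaphthalene-1-carboxylate F1 (configuration at C1, C6 and C8a as in 11). Hydrogenation of F1 (H2, Pd/C, EtOAc) from the face opposite the angular methyl returns to 11.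

Step 8. What may go wrong: enolisation of the keto ester by the ylide instead of olefination, migration of the new alkene into conjugation with the ester, and epimerisation at C9. Fallback (remove the acidifying ester first): from 11, LiAlH4 should give the diol 6-[(tert-butyldiphenylsilyl)oxy]-1-(hydroxymethyl)-5,5,8a-trimethyldecahydronaphthalen-2-ol F2. TBSCl/imidazole at 0 °C silylates only the primary hydroxyl to give the mono-TBS ether F3. Dess–Martin periodinane gives the C8 ketone F4. Ph3P=CH2 gives the methylidene TBS ether F5. PPTS in MeOH removes the primary silyl group and returns to 13.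

Step 11. What may go wrong: sluggish Grignard formation, homocoupling, and attack at the substituted allylic terminus. Fallback (sulfone alkylation): from 13, PhSSPh/PBu3 should give the phenyl sulfide F6, and H2O2 with catalytic (NH4)6Mo7O24 the phenyl sulfone F7. Deprotonation with n-BuLi (THF/HMPA, −78 °C) and alkylation with (2E,6E)-farnesyl bromide gives the C11-sulfonyl coupling product F8. Na(Hg)/Na2HPO4 in MeOH removes the sulfonyl group and returns to 17.

**Further compounds**
F1 | step 7 | ethyl 6-[(tert-butyldiphenylsilyl)oxy]-5,5,8a-trimethyl-2-oxo-1,2,3,5,6,7,8,8a-octahydronaphthalene-1-carboxylate (configuration as in 11) | O=C1CC=C2C(C)(C)[C@@H](O[Si](c3ccccc3)(c3ccccc3)C(C)(C)C)CC[C@]2(C)[C@H]1C(=O)OCC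
F2 | step 8 | 6-[(tert-butyldiphenylsilyl)oxy]-1-(hydroxymethyl)-5,5,8a-trimethyldecahydronaphthalen-2-ol (C2 epimers, ring configuration as in 11) | OC1CC[C@H]2C(C)(C)[C@@H](O[Si](c3ccccc3)(c3ccccc3)C(C)(C)C)CC[C@]2(C)[C@H]1CO
F3 | step 8 | 1-{[(tert-butyldimethylsilyl)oxy]methyl}-6-[(tert-butyldiphenylsilyl)oxy]-5,5,8a-trimethyldecahydronaphthalen-2-ol | OC1CC[C@H]2C(C)(C)[C@@H](O[Si](c3ccccc3)(c3ccccc3)C(C)(C)C)CC[C@]2(C)[C@H]1CO[Si](C)(C)C(C)(C)C
F4 | step 8 | 1-{[(tert-butyldimethylsilyl)oxy]methyl}-6-[(tert-butyldiphenylsilyl)oxy]-5,5,8a-trimethyloctahydronaphthalen-2(1H)-one | O=C1CC[C@H]2C(C)(C)[C@@H](O[Si](c3ccccc3)(c3ccccc3)C(C)(C)C)CC[C@]2(C)[C@H]1CO[Si](C)(C)C(C)(C)C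
F5 | step 8 | 1-{[(tert-butyldimethylsilyl)oxy]methyl}-6-[(tert-butyldiphenylsilyl)oxy]-5,5,8a-trimethyl-2-methylidenedecahydronaphthalene | C=C1CC[C@H]2C(C)(C)[C@@H](O[Si](c3ccccc3)(c3ccccc3)C(C)(C)C)CC[C@]2(C)[C@H]1CO[Si](C)(C)C(C)(C)C
F6 | step 11 | 6-[(tert-butyldiphenylsilyl)oxy]-5,5,8a-trimethyl-2-methylidene-1-[(phenylsulfanyl)methyl]decahydronaphthalene (configuration as in 13) | C=C1CC[C@H]2C(C)(C)[C@@H](O[Si](c3ccccc3)(c3ccccc3)C(C)(C)C)CC[C@]2(C)[C@H]1CSc4ccccc4
F7 | step 11 | 1-[(benzenesulfonyl)methyl]-6-[(tert-butyldiphenylsilyl)oxy]-5,5,8a-trimethyl-2-methylidenedecahydronaphthalene | C=C1CC[C@H]2C(C)(C)[C@@H](O[Si](c3ccccc3)(c3ccccc3)C(C)(C)C)CC[C@]2(C)[C@H]1CS(=O)(=O)c4ccccc4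
F8 | step 11 | 1-[(3E,7E)-1-(benzenesulfonyl)-4,8,12-trimethyltrideca-3,7,11-trien-1-yl]-6-[(tert-butyldiphenylsilyl)oxy]-5,5,8a-trimethyl-2-methylidenedecahydronaphthalene (epimers at the sulfonyl carbon) | C=C1CC[C@H]2C(C)(C)[C@@H](O[Si](c3ccccc3)(c3ccccc3)C(C)(C)C)CC[C@]2(C)[C@H]1C(C/C=C(\C)CC/C=C(\C)CCC=C(C)C)S(=O)(=O)c4ccccc4
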